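The disconnection on which everything rests is the bond between C2, the oxygen-bearing quaternary stereocentre of the dihydropyran ring, and C1' of the polyprenyl chain. Because C2 carries oxygen, it can be reached from an enantiopure secondary benzoate: the (S)-2,4,6-triisopropylbenzoate of a 4-arylbutan-2-ol is lithiated at the carbinol carbon and captured by homofarnesyl neopentyl glycol boronate. A stereospecific 1,2-metallate shift expels the benzoate, joins the arene half to the C16 chain and fixes C2; oxidation returns oxygen to C2 as a tertiary carbinol. The open-chain precursor thus carries the C2 oxygen as a leaving group. The O1–C8a bond is closed last, through the para-quinone, without touching C2.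

Key step: step 6

Remark on the chemistry: the target is read as (2R,3'E,7'E)-β-tocotrienol; compounds 1, 3, 7 and 8 are assumed to be commercial; chroman locants (O1, C2, C4a, C8a, C1') are also used for the corresponding atoms of the open-chain precursors.

Step 1
Reactants: 1 1,4-dimethoxy-2,5-dimethylbenzene
Product: 2 1-(chloromethyl)-2,5-dimethoxy-3,6-dimethylbenzene
Conditions: (CH2O)n (1.0 equiv), conc. HCl, AcOH, 45 °C
Reagents that add atoms: formaldehyde (from paraformaldehyde) C=O; hydrogen chloride Cl
Why: Blanc chloromethylation: protonated formaldehyde attacks one of the two equivalent free ring positions, each activated by an ortho methoxy group, and the limiting amount of formaldehyde should hold the reaction at the monoadduct.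

Step 2
Reactants: 2 1-(chloromethyl)-2,5-dimethoxy-3,6-dimethylbenzene; 3 (R)-propylene oxide
Product: 5 (2R)-4-(2,5-dimethoxy-3,6-dimethylphenyl)butan-2-ol, via benzylmagnesium chloride 4 (not isolated)
Conditions: Mg, THF, 0 °C; then CuI (10 mol%), 3, −30 °C → 0 °C
Reagents that add atoms: none
Why: Copper-catalysed Grignard opening of an epoxide: the benzylic organometal attacks the unsubstituted carbon of 3 in an SN2 sense, so the stereocentre of the chiral-pool epoxide is carried unchanged into the (R)-carbinol.

Step 3
Reactants: 5 (2R)-4-(2,5-dimethoxy-3,6-dimethylphenyl)butan-2-ol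
Product: 6 (2S)-4-(2,5-dimethoxy-3,6-dimethylphenyl)butan-2-yl 2,4,6-triisopropylbenzoate
Conditions: 2,4,6-triisopropylbenzoic acid, PPh3, DIAD, THF, 0 °C → rt
Reagents that add atoms: 2,4,6-triisopropylbenzoic acid CC(C)c1cc(C(C)C)c(C(=O)O)c(C(C)C)c1
Why: Mitsunobu esterification: the carboxylate displaces the activated hydroxyl with SN2 inversion, turning the (R)-alcohol into the (S)-benzoate whose hindered carbonyl later resists attack by sBuLi.

Step 4
Reactants: 7 (2E,6E)-farnesyl bromide; 8 bis(4,4,5,5-tetramethyl-1,3,2-dioxaborolan-2-yl)methane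
Product: 10 4,4,5,5-tetramethyl-2-[(3E,7E)-4,8,12-trimethyltrideca-3,7,11-trien-1-yl]-1,3,2-dioxaborolane, via boryl carbanion 9 (not isolated)
Conditions: NaOtBu, THF, 0 °C → rt
Reagents that add atoms: none
Why: Deborylative alkylation of a geminal bis(boronate): tert-butoxide removes one boryl group to give the boron-stabilised carbanion 9, which should displace the primary allylic bromide in an SN2 sense and so add one CH2B unit without touching the E-configured alkenes.

Step 5
Reactants: 10 4,4,5,5-tetramethyl-2-[(3E,7E)-4,8,12-trimethyltrideca-3,7,11-trien-1-yl]-1,3,2-dioxaborolane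
Product: 12 5,5-dimethyl-2-[(3E,7E)-4,8,12-trimethyltrideca-3,7,11-trien-1-yl]-1,3,2-dioxaborinane, via boronic acid 11 (not isolated)
Conditions: NaIO4, NH4OAc, acetone/H2O, rt; then neopentyl glycol, MgSO4, pentane, rt
Reagents that add atoms: 2,2-dimethylpropane-1,3-diol (neopentyl glycol) CC(C)(CO)CO
Why: Boronic ester exchange: periodate cleaves the pinacol released by hydrolysis so that the free boronic acid 11 forms and condenses with the 1,3-diol to the less hindered dioxaborinane needed for boronate formation at a tertiary carbanion.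

Step 6
Reactants: 6 (2S)-4-(2,5-dimethoxy-3,6-dimethylphenyl)butan-2-yl 2,4,6-triisopropylbenzoate; 12 5,5-dimethyl-2-[(3E,7E)-4,8,12-trimethyltrideca-3,7,11-trien-1-yl]-1,3,2-dioxaborinane
Product: 16 (3R,6E,10E)-1-(2,5-dimethoxy-3,6-dimethylphenyl)-3,7,11,15-tetramethylhexadeca-6,10,14-trien-3-ol, via lithiated benzoate 13 (not isolated), via boronate complex 14 (not isolated), via tertiary boronic ester 15 (not isolated)
Conditions: sBuLi (1.6 equiv), TMEDA (6 equiv), CPME, −60 °C; then 12 (2 equiv), −60 °C → 50 °C; then aq. NaOH, H2O2, THF, 0 °C → rt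
Reagents that add atoms: hydrogen peroxide OO
Why: sBuLi/TMEDA, directed by the benzoate carbonyl, removes the carbinol hydrogen of 6 to give the configurationally stable α-oxy organolithium 13 with retention, which adds to the boron of 12 with retention to give boronate 14; on warming, the homofarnesyl group migrates from boron to carbon anti to the departing 2,4,6-triisopropylbenzoate (1,2-metallate rearrangement with inversion at carbon), forming the C1'–C2 bond in 15, and alkaline H2O2 then replaces boron by hydroxyl with retention. The closest known reaction type is the lithiation–borylation–oxidation of unactivated secondary dialkyl 2,4,6-triisopropylbenzoates with primary alkyl neopentyl glycol boronates, a class to which 6 and 12 belong. No ring is closed in this step. The new quaternary stereocentre is controlled only by the (S) configuration of 6, which is relayed stereospecifically (retention, retention, inversion, retention) to the (R)-carbinol. The step needs site-selective deprotonation at the carbinol carbon over the single ring hydrogen and the benzylic methyl groups of the dimethoxyarene, which the carbonyl-directed lithiation at low temperature should secure. It also needs clean boronate formation at a hindered tertiary carbanion, which the small neopentyl glycol ester and the unbranched migrating group favour.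

Step 7
Reactants: 16 (3R,6E,10E)-1-(2,5-dimethoxy-3,6-dimethylphenyl)-3,7,11,15-tetramethylhexadeca-6,10,14-trien-3-ol
Product: 17 3-[(3R,6E,10E)-3-hydroxy-3,7,11,15-tetramethylhexadeca-6,10,14-trien-1-yl]-2,5-dimethyl-1,4-benzoquinone
Conditions: (NH4)2Ce(NO3)6 (2.5 equiv), MeCN/H2O, 0 °C
Reagents that add atoms: water O
Why: Oxidative demethylation of a para-dimethoxyarene by tetravalent cerium gives the para-quinone under conditions that should leave trisubstituted alkenes and the tertiary carbinol untouched, so the stereocentre is not involved.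

Step 8
Reactants: 17 3-[(3R,6E,10E)-3-hydroxy-3,7,11,15-tetramethylhexadeca-6,10,14-trien-1-yl]-2,5-dimethyl-1,4-benzoquinone
Product: 19 (2R)-2,5,8-trimethyl-2-[(3E,7E)-4,8,12-trimethyltrideca-3,7,11-trien-1-yl]-3,4-dihydro-2H-chromen-6-ol (β-tocotrienol), via cyclic methyl ketal 18 (not isolated)
Conditions: HC(OMe)3, camphorsulfonic acid (cat.), MeOH, rt; then L-ascorbic acid (excess), MeOH, rt
Reagents that add atoms: none
Why: Quinone ketalization followed by reductive aromatization: the tertiary hydroxyl adds to the adjacent quinone carbonyl (6-exo-trig) and the hemiketal is trapped as methyl ketal 18, which loses methanol under acid to the chromanoxylium ion that ascorbic acid reduces to the chromanol, so the C2–O bond is never broken and C2 keeps the R configuration.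

Compound list

1 | 1,4-dimethoxy-2,5-dimethylbenzene | COc1cc(C)c(OC)cc1C | starting material
2 | 1-(chloromethyl)-2,5-dimethoxy-3,6-dimethylbenzene | COc1c(CCl)c(C)c(OC)cc1C | intermediate
3 | (R)-propylene oxide, (2R)-2-methyloxirane | C[C@@H]1CO1 | starting material
4 | (2,5-dimethoxy-3,6-dimethylbenzyl)magnesium chloride | COc1c(C[Mg]Cl)c(C)c(OC)cc1C | intermediate
5 | (2R)-4-(2,5-dimethoxy-3,6-dimethylphenyl)butan-2-ol | C[C@@H](O)CCc1c(OC)c(C)cc(OC)c1C | intermediate
6 | (2S)-4-(2,5-dimethoxy-3,6-dimethylphenyl)butan-2-yl 2,4,6-triisopropylbenzoate | C[C@H](OC(=O)c1c(C(C)C)cc(C(C)C)cc1C(C)C)CCc1c(OC)c(C)cc(OC)c1C | intermediate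
7 | (2E,6E)-farnesyl bromide, (2E,6E)-1-bromo-3,7,11-trimethyldodeca-2,6,10-triene | CC(C)=CCC/C(C)=C/CC/C(C)=C/CBr | starting material
8 | bis(4,4,5,5-tetramethyl-1,3,2-dioxaborolan-2-yl)methane | CC1(C)OB(CB2OC(C)(C)C(C)(C)O2)OC1(C)C | starting material
9 | sodium (4,4,5,5-tetramethyl-1,3,2-dioxaborolan-2-yl)methanide | [Na+].[CH2-]B1OC(C)(C)C(C)(C)O1 | intermediate
10 | 4,4,5,5-tetramethyl-2-[(3E,7E)-4,8,12-trimethyltrideca-3,7,11-trien-1-yl]-1,3,2-dioxaborolane (homofarnesyl pinacol boronate) | CC(C)=CCC/C(C)=C/CC/C(C)=C/CCB1OC(C)(C)C(C)(C)O1 | intermediate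
11 | [(3E,7E)-4,8,12-trimethyltrideca-3,7,11-trien-1-yl]boronic acid | CC(C)=CCC/C(C)=C/CC/C(C)=C/CCB(O)O | intermediate
12 | 5,5-dimethyl-2-[(3E,7E)-4,8,12-trimethyltrideca-3,7,11-trien-1-yl]-1,3,2-dioxaborinane (homofarnesyl neopentyl glycol boronate) | CC(C)=CCC/C(C)=C/CC/C(C)=C/CCB1OCC(C)(C)CO1 | intermediate
13 | (S)-configured α-lithiated benzoate: 6 with lithium in place of the carbinol hydrogen | C[C@]([Li])(OC(=O)c1c(C(C)C)cc(C(C)C)cc1C(C)C)CCc1c(OC)c(C)cc(OC)c1C | intermediate
14 | lithium boronate complex: the carbinol carbon of 6 bonded to the tetracoordinate boron of 12 (boron in place of lithium, retention) | [Li+].C[C@]([B-]1(CC/C=C(\C)CC/C=C(\C)CCC=C(C)C)OCC(C)(C)CO1)(OC(=O)c1c(C(C)C)cc(C(C)C)cc1C(C)C)CCc1c(OC)c(C)cc(OC)c1C | intermediate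
15 | 2-[(3S,6E,10E)-1-(2,5-dimethoxy-3,6-dimethylphenyl)-3,7,11,15-tetramethylhexadeca-6,10,14-trien-3-yl]-5,5-dimethyl-1,3,2-dioxaborinane (boron where the hydroxyl of 16 will stand) | CC(C)=CCC/C(C)=C/CC/C(C)=C/CC[C@@](C)(B1OCC(C)(C)CO1)CCc1c(OC)c(C)cc(OC)c1C | intermediate
16 | (3R,6E,10E)-1-(2,5-dimethoxy-3,6-dimethylphenyl)-3,7,11,15-tetramethylhexadeca-6,10,14-trien-3-ol | CC(C)=CCC/C(C)=C/CC/C(C)=C/CC[C@@](C)(O)CCc1c(OC)c(C)cc(OC)c1C | intermediate
17 | 3-[(3R,6E,10E)-3-hydroxy-3,7,11,15-tetramethylhexadeca-6,10,14-trien-1-yl]-2,5-dimethyl-1,4-benzoquinone | CC(C)=CCC/C(C)=C/CC/C(C)=C/CC[C@@](C)(O)CCC1=C(C)C(=O)C=C(C)C1=O | intermediate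
18 | (2R)-8a-methoxy-2,5,8-trimethyl-2-[(3E,7E)-4,8,12-trimethyltrideca-3,7,11-trien-1-yl]-2,3,4,8a-tetrahydro-6H-chromen-6-one (both C8a epimers) | CC(C)=CCC/C(C)=C/CC/C(C)=C/CC[C@]1(C)CCC2=C(C)C(=O)C=C(C)C2(OC)O1 | intermediate
19 | (2R)-2,5,8-trimethyl-2-[(3E,7E)-4,8,12-trimethyltrideca-3,7,11-trien-1-yl]-3,4-dihydro-2H-chromen-6-ol (β-tocotrienol) | CC(C)=CCC/C(C)=C/CC/C(C)=C/CC[C@]1(C)CCc2c(C)c(O)cc(C)c2O1 | target

Total step count: 8.
Longest linear sequence: 6 steps (steps 1, 2, 3, 6, 7, 8); the boronate branch (steps 4, 5) joins at step 6.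

Steps most likely to fail

Step 8. The quinone may be reduced to the hydroquinone faster than the tertiary hydroxyl is locked into the ketal, or the ketal may revert by hydrolysis, so that ring-opened material is returned.

Step 6. Competing metalation of the electron-rich arene (ring hydrogen or benzylic methyl groups) or slow, reversible boronate formation at the hindered carbanion may return unreacted or protonated benzoate. The fallback exchanges the roles of the partners so that the lithiated component carries no arene and the migrating group is the arylethyl unit. It sets out from chloride 2: deborylative alkylation with 8 (NaOtBu, THF) gives 2-[2-(2,5-dimethoxy-3,6-dimethylphenyl)ethyl]-4,4,5,5-tetramethyl-1,3,2-dioxaborolane F1, and exchange as in step 5 gives the neopentyl glycol ester F2. Commercial (5E,9E)-farnesylacetone F3 is reduced by an (S)-selective alcohol dehydrogenase (NADPH, isopropanol, buffer) to (2S,5E,9E)-6,10,14-trimethylpentadeca-5,9,13-trien-2-ol F4. Mitsunobu esterification with 2,4,6-triisopropylbenzoic acid inverts this to the (2R)-benzoate F5. Lithiation of F5 (sBuLi, TMEDA, CPME, −60 °C), capture with F2, 1,2-migration and oxidation should come back to the route at 16. The joining bond is then C2–C3 instead of C1'–C2, with the same stereochemical relay.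

Step 4. The boron-stabilised carbanion may attack the tertiary terminus of the allylic bromide (allylic transposition), or the product may be alkylated a second time. The fallback installs boron first and the extra carbon second. It sets out from bromide 7: borylation with B2pin2 under zerovalent palladium catalysis (Pd2(dba)3, DMSO, 50 °C) at the unhindered terminus of the π-allyl intermediate gives (2E,6E)-farnesyl pinacol boronate F6. Matteson homologation with LiCH2Cl (BrCH2Cl, nBuLi, THF, −78 °C → rt) then inserts the missing methylene by 1,2-migration of the allyl group and comes back to the route at 10.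

Further compounds

F1 | step 6 | 2-[2-(2,5-dimethoxy-3,6-dimethylphenyl)ethyl]-4,4,5,5-tetramethyl-1,3,2-dioxaborolane | COc1c(CCB2OC(C)(C)C(C)(C)O2)c(C)c(OC)cc1C
F2 | step 6 | 2-[2-(2,5-dimethoxy-3,6-dimethylphenyl)ethyl]-5,5-dimethyl-1,3,2-dioxaborinane | COc1c(CCB2OCC(C)(C)CO2)c(C)c(OC)cc1C
F3 | step 6 | (5E,9E)-6,10,14-trimethylpentadeca-5,9,13-trien-2-one (farnesylacetone, commercial) | CC(C)=CCC/C(C)=C/CC/C(C)=C/CCC(C)=O
F4 | step 6 | (2S,5E,9E)-6,10,14-trimethylpentadeca-5,9,13-trien-2-ol | CC(C)=CCC/C(C)=C/CC/C(C)=C/CC[C@H](C)O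
F5 | step 6 | (2R,5E,9E)-6,10,14-trimethylpentadeca-5,9,13-trien-2-yl 2,4,6-triisopropylbenzoate | CC(C)=CCC/C(C)=C/CC/C(C)=C/CC[C@@H](C)OC(=O)c1c(C(C)C)cc(C(C)C)cc1C(C)C
F6 | step 4 | 4,4,5,5-tetramethyl-2-[(2E,6E)-3,7,11-trimethyldodeca-2,6,10-trien-1-yl]-1,3,2-dioxaborolane | CC(C)=CCC/C(C)=C/CC/C(C)=C/CB1OC(C)(C)C(C)(C)O1
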